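## Structural features

GA55 is a C19 gibberellin in which a cyclohexane ring A (C1, C2, C3, C4, C5, C10) and a cyclopentane ring B (C5, C6, C8, C9, C10) share the C5–C10 bond; ring B is fused through C8–C9 to a bicyclo[3.2.1]octane made of ring C (C8, C9, C11, C12, C13, C14) and ring D (C8, C14, C13, C16, C15), and a γ-lactone (C19 carbonyl on C4, oxygen on C10) bridges ring A on the face opposite to the 1- and 3-hydroxyls. There are nine stereocentres (C1, C3, C4, C5, C6, C8, C9, C10, C13); four are fully substituted (C4, C8, C10, C13), and C4, C5, C6, C8, C9 and C10 stand next to one another around ring B. The functional groups are two axial, mutually syn secondary alcohols at C1 and C3, the C18 methyl on C4, the C7 carboxylic acid on C6 trans to C4, the bridgehead tertiary alcohol at C13 and the exocyclic C16=C17 alkene. Fragile points are the 3β-hydroxy lactone (retro-aldol at C3–C4 under base), the 1-hydroxy-3-ketone stage of ring A (β-elimination), the allylic tertiary alcohol beside the 1,1-disubstituted alkene (acid-induced skeletal rearrangement) and C6–H once C7 is a carbonyl group. The real difficulty is not the bicyclooctane but the crowded cyclopentane: the lactone must sit cis-fused on ring B between the quaternary carbons C8 and C10, with C5, C6 and C10 in the correct sense relative to C8 and C9. The key step exploits the fact that the lactone ring C19–C4–C5–C10–O shares its C5–C10 bond with ring B, so C5 can be the β-carbon of a C19 enal and C10 a ketone carbon, and one operation forms both C5–C10 and O–C19. Ring A can then be closed over the lactone by a C1–C2 aldol between a C4 acetyl group and a C10-bound aldehyde, which installs the 1-oxygen directly.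

## Logic of the disconnections

29 ⇒ 28 ⇒ 27. No skeletal bond is cut: the C7 carboxyl is taken back to a primary alcohol and the C7 and C13 oxygens to silyl ethers. The reason is that a C7 carbonyl would make C6–H acidic during every enolate step. The gain is that C7 travels as one inert ether from 16 onward. The demand is a final oxidation that selects the primary alcohol of 28 over two secondary and one tertiary hydroxyl.

27 ⇒ 26. The C3–H bond is cut (carbinol to ketone). The base-labile 3β-hydroxy lactone then appears only at the end, and the C3 carbonyl of 26 is the group that activates C2. The demand is hydride delivery to the α face of C3.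

26 ⇒ 25. C1–C2 is cut (aldol), which opens ring A and leaves in 25 only the B/C/D lactone with a C4 acetyl group and a C1 aldehyde. The 1-oxygen comes from the aldehyde at the right oxidation level. The demand is a ketol that does not dehydrate and a C1 centre set anti to the C10–O bond.

25 ⇒ 24 ⇒ 23 ⇒ 21 + 22. C3–C4 is cut (aldol of the C4 lactone enolate with 22; the C1 and C3 oxidation levels are adjusted in between). C4 is the only acidic carbon of 21, so the quaternary centre and the two-carbon unit come off in one cut. The demand is attack on the convex face of the cis-fused lactone/ring B unit.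

21 ⇒ 20. C5–C10 and O–C19 are cut (key step). Ring B, the lactone and the centres C4, C5 and C10 disappear together, and 20 keeps only C6, C8, C9 and C13. The demand is a homoenolate at C5 that adds to the C10 ketone faster than it is protonated, with C4 trans to C7 and the C1 arm trans to C11.

20 ⇒ 18 + 19. C4=C5 is cut (Wittig). This removes the enal and its methyl branch and leaves a C5 aldehyde. The demand is (E) geometry and reaction at the aldehyde only, without loss of configuration at C6 or C9.

18 ⇒ 17 ⇒ 16. No skeletal bond is cut: the C5 aldehyde and C10 ketone are traced to a diol and the diol to a δ-lactone (C5 carbonyl, oxygen on C10). The lactone ties the two oxygens together and gives a rigid tricycle in which C6 can be controlled. The demand is an oxidation of 17 that does not return to 16 through a lactol.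

16 ⇒ 15 ⇒ 13 + 14. C6–C7 is cut (lactone enolate plus 14). C6 becomes a methylene group and the last exocyclic stereocentre is removed. The demand is attack on the face of C6 anti to C14.

13 ⇒ 12 ⇒ 11. C13–C16 is cut (ketyl–alkyne), which opens ring D to a cyclohexanone with an angular prop-2-ynyl group; C13 loses its stereocentre because the bridge can only close cis. The demand is a ketyl that cyclises faster than it is reduced further.

11 ⇒ 10 ⇒ 9 ⇒ 8 ⇒ 6 + 7. C6–C8 is cut (tethered malonate Michael addition), then the ester C–O bond. The quaternary C8 becomes the β-carbon of an enone, and its configuration is dictated by the tether from C10. The demand is conjugate addition to a β,β-disubstituted enone without base-induced isomerisation of the skipped enyne.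

6 ⇒ 5 ⇒ 3 + 4. C8–C15 is cut (1,2-addition of 4, then enone transposition). This takes the three-carbon alkyne arm off and returns ring C to a 1,3-diketone monoketal. The demand is propargyl rather than allenyl transfer, and dehydration toward C14.

3 ⇒ 1 + 2. C9–C10 is cut (aldol). Two achiral commercial pieces remain, and the absolute configuration of the whole route is set here by an amino-acid catalyst. The demand is anti selectivity and reaction at the α-methylene of 1 remote from the ketal.

## Other disconnections considered

Alternative 1: The cut is at C9–C11 and C8–C15 on a preformed ring B. In the forward step CuBr·SMe2 with a chiral ferrocenyl diphosphine adds Grignard reagent A2 to C9 of the cyclopentenone ester A1, and the enolate carbon C8 is alkylated in the same flask by bromide A3 to give A4.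
- In its favour: one catalytic asymmetric operation sets C9 and the quaternary C8; the trans relationship follows from alkylation anti to the new C9 arm; three pieces are joined at once.
- Against it here: ring B exists before the lactone, so C4 and the lactone oxygen must later be attached to a finished, crowded cyclopentane whose C5 is an unactivated methylene and whose C10 is a ketal. The C6 ketone still needs a one-carbon homologation with control of C6, and A1 is a doubly activated enone prone to self-condensation.
- Comparison: on structure, A4 is the better solution for C8 and C9 (one step against steps 1–5 of the chosen plan) and equal in absolute control. On mechanism both plans use enolate chemistry for C8, but the chosen plan sets C5, C10 and the lactone in one ring-forming event, whereas from A4 they would be introduced one at a time. On step economy A4 is reached faster than 11, but the distance from A4 to the target (rings C, D and A, lactone, C7) is longer.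

Alternative 2: The cut is at C13–C14 and C13–C16. In the forward step SmI2 with NiI2 reduces the C14–I bond of A5 and C14 adds to the C13 ester carbon (ring C); after addition of (Me2N)3PO and tBuOH the C13 ketyl adds to C16 (ring D), giving A6.
- In its favour: two rings, the C13 carbinol and the exocyclic alkene form in one step, and C13 is fixed by the bridge. For rings C and D this is better in step count than the chosen plan.
- Against it here: three electron-transfer events must occur in the right order (neopentyl C–I reduction, acyl substitution that stops at the ketone, ketyl formation before over-reduction), with ketone reduction and pinacol coupling as side paths. A5 needs a long preparation with four different arms on the cyclopentane.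
- Comparison: on structure, A6 still lacks C4, the lactone and ring A, and its C10 ketal and C5 methylene pose the same late problem as in Alternative 1. On mechanism the chosen plan uses the same ketyl–alkyne event (step 6) but alone, on a ketone already in ring C, which is less ambitious and more reliable; the outcome at C13 is equal. On step economy the alternative wins for the bicyclooctane and loses for the lactone.

Alternative 3: The cut is at C1–C2. In the forward step a secondary amine converts the C4 acetyl group of A7 into its enamine, and C2 adds to the aldehyde carbon C1 over the lactone bridge to give A8.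
- In its favour: it delivers the 1β-hydroxyl and the 3-ketone at the right oxidation levels under mild organocatalytic conditions. Because C7 is already an ester in A7, the end is only reduction and desilylation; on this point it is better than the chosen plan, which ends with an oxidation at C7 beside free hydroxyls.
- Against it here: as a strategic step it forms one ring, one bond and one stereocentre, and presupposes the whole B/C/D lactone A7, which is the hard part. With C7 as an ester, C6–H is acidic whenever C4 has to be enolised.
- Comparison: it is a complement rather than a rival; the chosen plan uses the same closure as step 17 (25 to 26), so structure, mechanism and stereocontrol are equal. The difference is the oxidation level of C7 at that stage: an ester in A7 costs about three more steps after the carbene annulation, a silyl ether in 25 costs one selective oxidation at the end.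

Key step: step 13

Remarks on the chemistry:
- Gibberellane numbering (C1–C19) is used for every intermediate.
- The stereodescriptors of the keto enal 20, of its annulation product 21 and of the target agree atom by atom, so no structural correction was needed. Two design changes are made: the C13 ether is triethylsilyl instead of trimethylsilyl, because it must survive two amide-base steps, a borohydride and several oxidations, and a free C13 hydroxyl would open the redox-esterification path in step 13; and C4 of 21 is treated as an uncontrolled centre, because it is re-enolised in step 14.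
- Assumption: metal enolates, metal alkoxides and catalyst-bound species are regarded as reactive forms of numbered compounds and carry no number.
- Assumption: 1, 2, 7, 19 and 22 are commercial, 4 is used as its commercial solution and 14 is generated from paraformaldehyde.

## Route

Step 1
Reactants: 1 1,4-dioxaspiro[4.5]decan-7-one; 2 (4-methoxybenzyloxy)acetaldehyde
Product: 3 (8S)-8-[(1R)-1-hydroxy-2-(4-methoxybenzyloxy)ethyl]-1,4-dioxaspiro[4.5]decan-7-one
Conditions: (S)-proline (20 mol %), DMSO, rt; 2 added slowly to 1 (3 equiv)
Reagents that add atoms: none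
Why: Proline-catalysed direct aldol reaction through the enamine of 1; the enamine forms at C9, the α-methylene remote from the ketal carbon, and adds to 2 through the hydrogen-bonded chair transition state, which should give the anti aldol with C9 (S) and the carbinol C10 (R). C10 is oxidised away in step 11, but its anti relationship places the C1 arm equatorial on the lactone ring made in step 4.

Step 2
Reactants: 3 (8S)-8-[(1R)-1-hydroxy-2-(4-methoxybenzyloxy)ethyl]-1,4-dioxaspiro[4.5]decan-7-one; 4 prop-2-yn-1-ylmagnesium bromide
Product: 6 (4R)-4-[(1R)-1-hydroxy-2-(4-methoxybenzyloxy)ethyl]-3-(prop-2-yn-1-yl)cyclohex-2-en-1-one, via Grignard adduct 5 (not isolated)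
Conditions: 4 (2.5 equiv), THF, −78 °C; then 1 M HCl, THF, rt
Reagents that add atoms: water, SMILES O
Why: Grignard 1,2-addition (the propargyl/allenyl reagent reacts by SE2′ and transfers the prop-2-ynyl group; one further equivalent is taken up by the free hydroxyl), then acid hydrolysis of the ketal and dehydration of the β-hydroxy ketone toward C14, an enone transposition of the Stork–Danheiser type. C9 is γ to the new enone and is not touched under these mild acidic conditions.

Step 3
Reactants: 6 (4R)-4-[(1R)-1-hydroxy-2-(4-methoxybenzyloxy)ethyl]-3-(prop-2-yn-1-yl)cyclohex-2-en-1-one; 7 allyl hydrogen malonate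
Product: 8 (1R)-1-[(1R)-4-oxo-2-(prop-2-yn-1-yl)cyclohex-2-en-1-yl]-2-(4-methoxybenzyloxy)ethyl prop-2-en-1-yl malonate
Conditions: DCC, DMAP (10 mol %), CH2Cl2, 0 °C
Reagents that add atoms: none
Why: Steglich esterification of the secondary C10 alcohol; the neutral conditions keep the base-sensitive enone with its skipped alkyne away from alkoxide.

Step 4
Reactants: 8 (1R)-1-[(1R)-4-oxo-2-(prop-2-yn-1-yl)cyclohex-2-en-1-yl]-2-(4-methoxybenzyloxy)ethyl prop-2-en-1-yl malonate
Product: 9 prop-2-en-1-yl 1-[(4-methoxybenzyloxy)methyl]-3,6-dioxo-4a-(prop-2-yn-1-yl)octahydro-1H-isochromene-4-carboxylate (isochromene C1 = C10, C3 = C5, C4 = C6, C4a = C8, C8a = C9; cis ring fusion, 1-substituent cis to 8a-H, C4 epimers)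
Conditions: Cs2CO3 (0.3 equiv), MeCN, rt
Reagents that add atoms: none
Why: Intramolecular Michael addition of the malonate carbon C6 to C8 of the enone (6-exo-trig); the three-atom tether from C10 can reach C8 only by axial attack on the face cis to the C9–C10 bond, so the lactone is cis-fused and the quaternary C8 carries the prop-2-ynyl group trans to C10. C6 is a malonate centre here and its configuration is immaterial.

Step 5
Reactants: 9 prop-2-en-1-yl 1-[(4-methoxybenzyloxy)methyl]-3,6-dioxo-4a-(prop-2-yn-1-yl)octahydro-1H-isochromene-4-carboxylate
Product: 11 1-[(4-methoxybenzyloxy)methyl]-4a-(prop-2-yn-1-yl)hexahydro-1H-isochromene-3,6-dione (cis-fused; C6 methylene), via malonic acid 10 (not isolated)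
Conditions: Pd(PPh3)4 (5 mol %), morpholine, THF, rt; then PhMe, 90 °C
Reagents that add atoms: none
Why: Tsuji–Trost deallylation with zerovalent palladium and morpholine as allyl acceptor, then thermal decarboxylation of the malonic acid half ester; no stereocentre is affected.

Step 6
Reactants: 11 1-[(4-methoxybenzyloxy)methyl]-4a-(prop-2-yn-1-yl)hexahydro-1H-isochromene-3,6-dione
Product: 12 tricyclic hydroxy lactone: δ-lactone (O on C10, C5 carbonyl, C6 methylene) cis-fused at C8–C9 to the bicyclo[3.2.1]octane bearing the bridgehead 13-hydroxyl and the 16-methylene; 10-(4-methoxybenzyloxy)methyl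
Conditions: SmI2 (3 equiv), HMPA, t-BuOH, THF, 0 °C
Reagents that add atoms: none
Why: Ketyl–alkyne reductive cyclisation: SmI2 reduces the C13 ketone to the ketyl, which adds 5-exo-dig to C16 of the axial prop-2-ynyl group, and the vinyl radical is reduced and protonated to the exocyclic methylene. The two-carbon bridge can only span C8 and C13 cis (diaxial on ring C), which fixes C13; the lactone and the PMB ether are inert under these conditions.

Step 7
Reactants: 12 tricyclic hydroxy lactone
Product: 13 13-O-triethylsilyl ether of 12
Conditions: TESOTf, 2,6-lutidine, CH2Cl2, −78 → 0 °C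
Reagents that add atoms: triethylsilyl trifluoromethanesulfonate, SMILES CC[Si](CC)(CC)OS(=O)(=O)C(F)(F)F
Why: Silylation of the bridgehead tertiary alcohol with a silyl triflate; the triethylsilyl ether is robust enough for the enolate, hydride and oxidation steps ahead and keeps a free hydroxyl out of the carbene step.

Step 8
Reactants: 13 13-O-triethylsilyl tricyclic lactone; 14 formaldehyde
Product: 15 6-(hydroxymethyl) lactone (C7 on C6 cis to C15 and trans to C14)
Conditions: LiN(iPr)2, THF, −78 °C; then 14 (gas), −78 °C; AcOH quench
Reagents that add atoms: none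
Why: Aldol addition of the lithium lactone enolate to formaldehyde. In the rigid tricycle the lactone is a chair fused to ring C with C14 axial on C8, so the electrophile should approach C6 axially on the face anti to C14, which puts C7 cis to C15 as the target requires; the cold quench keeps the kinetic epimer.

Step 9
Reactants: 15 6-(hydroxymethyl) lactone
Product: 16 7-O-tert-butyldimethylsilyl ether of 15
Conditions: TBSCl, imidazole, DMF, 0 °C → rt
Reagents that add atoms: tert-butyldimethylsilyl chloride, SMILES CC(C)(C)[Si](C)(C)Cl
Why: Standard silylation of the primary alcohol; weakly basic imidazole avoids retro-aldol or dehydration of the β-hydroxy lactone.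

Step 10
Reactants: 16 7-O-silyl lactone
Product: 17 diol with C5 primary and C10 secondary hydroxyls on the bicyclo[3.2.1]octane (13-OTES, 7-OTBS, 1-OPMB)
Conditions: LiBH4, THF, 0 °C → rt
Reagents that add atoms: none
Why: Borohydride reduction of the lactone to the 1,5-diol; silyl ethers, PMB ether and alkene are inert, and the low temperature and non-basic work-up avoid silyl migration between the two one-carbon arms on C6.

Step 11
Reactants: 17 diol
Product: 18 keto aldehyde (C10 ketone, C5 aldehyde)
Conditions: (COCl)2, DMSO, CH2Cl2, −78 °C; iPr2NEt, −78 → −20 °C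
Reagents that add atoms: none
Why: Swern oxidation: both hydroxyls are converted into alkoxysulfonium salts before base is added, so the C5 aldehyde cannot be trapped by the C10 hydroxyl as a lactol and oxidised back to 16. The hindered amine at low temperature limits epimerisation at C6 and C9.

Step 12
Reactants: 18 keto aldehyde; 19 2-(triphenylphosphoranylidene)propanal
Product: 20 keto enal: bicyclo[3.2.1]octane with the C9 (4-methoxybenzyloxy)acetyl group and, on C8, the C6 stereocentre bearing CH2OTBS and the (E)-2-methylpropenal unit
Conditions: PhMe, 80 °C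
Reagents that add atoms: none
Why: Wittig olefination with the formyl-stabilised ylide, which reacts with the aldehyde only (the ketone is inert) and gives the (E)-2-methyl enal.

Step 13
Reactants: 20 keto enal
Product: 21 B/C/D tricycle with cis-fused α-methyl γ-lactone (C19–C4–C5–C10–O; 13-OTES, 7-OTBS, 1-OPMB)
Conditions: 2-mesityl-6,7-dihydro-5H-pyrrolo[2,1-c][1,2,4]triazol-2-ium chloride (20 mol %), DBU (15 mol %), THF, 40 °C
Reagents that add atoms: none
Why: The carbene adds to the C19 aldehyde and the resulting Breslow intermediate is nucleophilic at C5 (homoenolate). C5 attacks the C10 ketone, whose α-alkoxy group raises its electrophilicity, in a 5-exo-trig closure that makes ring B. Proton transfer to C4 gives the acyl azolium, which the C10 alkoxide captures in a second 5-exo-trig closure that makes the γ-lactone and releases the catalyst. The closest known reaction type is the carbene-catalysed homoenolate annulation of enals with ketones to γ-butyrolactones, which is also known with tethered ketones. Only the arrangement with C4 and the C10 oxygen cis on the new cyclopentane can lactonise, and within it C4 goes trans to C7 on C6 and the C1 arm trans to C11 on C9, which are both 1,2-trans placements and together give the natural configuration at C5 and C10. C4 is set by protonation and is not controlled; both epimers converge in step 14. The step needs homoenolate addition to win over protonation at C5, redox esterification and enolisation of the ketone; this is secured by the absence of any free hydroxyl, by the non-acidic C6–H (C7 is a silyl ether) and by using less DBU than azolium salt, so that no free amidine epimerises C9 or enolises C1.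

Step 14
Reactants: 21 tricyclic lactone; 22 acetaldehyde
Product: 23 4-(1-hydroxyethyl) lactone (C4 quaternary, C3 carbinol epimers)
Conditions: LiN(iPr)2, THF, −78 °C; then 22; AcOH, −78 °C
Reagents that add atoms: none
Why: Aldol addition of the C4 lithium enolate to acetaldehyde; the lactone and ring B form a cis-bicyclo[3.3.0] unit, so the aldehyde should add on the convex face (anti to C6 and C9, syn to H5 and the C1 arm), which puts C3 cis to C1 and the methyl group on the ring B side as in the target. The carbinol centre is removed in step 16.

Step 15
Reactants: 23 4-(1-hydroxyethyl) lactone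
Product: 24 diol with free C1 and C3 hydroxyls
Conditions: DDQ, CH2Cl2/pH 7 buffer, 0 °C
Reagents that add atoms: none
Why: Oxidative cleavage of the PMB ether by DDQ (benzylic hydride abstraction, then hydrolysis of the oxocarbenium ion); silyl ethers, lactone and the 1,1-disubstituted alkene are not affected.

Step 16
Reactants: 24 diol
Product: 25 4-acetyl lactone with C1 aldehyde on C10
Conditions: (COCl)2, DMSO, CH2Cl2, −78 °C; iPr2NEt, −78 → 0 °C
Reagents that add atoms: none
Why: Swern oxidation of the secondary C3 and primary C1 alcohols in one operation; simultaneous activation prevents a lactol between C1 and the C3 hydroxyl, and the C1 aldehyde sits on a fully substituted carbon so it can neither enolise nor epimerise.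

Step 17
Reactants: 25 4-acetyl C1 aldehyde
Product: 26 1β-hydroxy-3-oxo tetracyclic lactone (13-OTES, 7-OTBS)
Conditions: proline (30 mol %; enantiomer chosen for the C1 configuration of 26), DMSO, rt
Reagents that add atoms: none
Why: Intramolecular aldol addition of the Hajos–Parrish type (6-enolexo): the enamine of the C4 acetyl group attacks the C1 aldehyde across the lactone bridge and the reaction stops at the ketol. In the chair-like transition state the aldehyde oxygen should point axial, anti to the C10–O bond (dipole minimisation, with the small hydrogen toward C11), which gives the 1β-alcohol.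

Step 18
Reactants: 26 1β-hydroxy-3-oxo lactone
Product: 27 1β,3β-diol (13-OTES, 7-OTBS)
Conditions: Et2BOMe, THF/MeOH (4:1), −78 °C; NaBH4; then MeOH, evaporate
Reagents that add atoms: none
Why: Narasaka–Prasad reduction: Et2BOMe ties the 1β-hydroxyl and the C3 carbonyl into a six-membered boron chelate on the β face, and NaBH4 then delivers hydride from the α face to give the syn (1β,3β) diol. The chelate also protects the ketol from retro-aldol and elimination.

Step 19
Reactants: 27 1β,3β-diol bis-silyl ether
Product: 28 tetraol (1β, 3β, 13-hydroxyls and C7 primary alcohol)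
Conditions: HF·pyridine, pyridine, THF, 0 °C → rt
Reagents that add atoms: none
Why: Fluoride cleavage of both silyl ethers; the buffered, slightly acidic medium avoids retro-aldol epimerisation at C3 and is mild enough to leave the 13-hydroxy-16-ene unit intact.

Step 20
Reactants: 28 tetraol
Product: 29 GA55
Conditions: TEMPO (20 mol %), PhI(OAc)2 (2.5 equiv), MeCN/H2O, rt
Reagents that add atoms: water, SMILES O
Why: Oxoammonium (TEMPO) oxidation with PhI(OAc)2 as terminal oxidant in aqueous acetonitrile takes the primary C7 alcohol through the aldehyde hydrate to the acid. The axial secondary hydroxyls at C1 and C3 and the tertiary 13-hydroxyl should react far more slowly, and the near-neutral medium protects the 3β-hydroxy lactone and the allylic tertiary alcohol.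

## Compound list

1 | 1,4-dioxaspiro[4.5]decan-7-one | O=C1CCCC2(C1)OCCO2 | starting material
2 | (4-methoxybenzyloxy)acetaldehyde | O=CCOCc1ccc(OC)cc1 | starting material
3 | (8S)-8-[(1R)-1-hydroxy-2-(4-methoxybenzyloxy)ethyl]-1,4-dioxaspiro[4.5]decan-7-one | O=C1CC2(OCCO2)CC[C@H]1[C@@H](O)COCc1ccc(OC)cc1 | intermediate
4 | prop-2-yn-1-ylmagnesium bromide | C#CC[Mg]Br | starting material
5 | (8S)-8-[(1R)-1-hydroxy-2-(4-methoxybenzyloxy)ethyl]-7-(prop-2-yn-1-yl)-1,4-dioxaspiro[4.5]decan-7-ol, both C7 epimers (not isolated) | OC1(CC#C)CC2(OCCO2)CC[C@H]1[C@@H](O)COCc1ccc(OC)cc1 | intermediate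
6 | (4R)-4-[(1R)-1-hydroxy-2-(4-methoxybenzyloxy)ethyl]-3-(prop-2-yn-1-yl)cyclohex-2-en-1-one | O=C1C=C(CC#C)[C@@H](CC1)[C@@H](O)COCc1ccc(OC)cc1 | intermediate
7 | allyl hydrogen malonate | C=CCOC(=O)CC(=O)O | starting material
8 | (1R)-1-[(1R)-4-oxo-2-(prop-2-yn-1-yl)cyclohex-2-en-1-yl]-2-(4-methoxybenzyloxy)ethyl prop-2-en-1-yl malonate | O=C1C=C(CC#C)[C@@H](CC1)[C@@H](OC(=O)CC(=O)OCC=C)COCc1ccc(OC)cc1 | intermediate
9 | prop-2-en-1-yl 1-[(4-methoxybenzyloxy)methyl]-3,6-dioxo-4a-(prop-2-yn-1-yl)octahydro-1H-isochromene-4-carboxylate, cis-fused, C4 (gibberellane C6) epimers | O=C1CC[C@H]2[C@H](COCc3ccc(OC)cc3)OC(=O)C(C(=O)OCC=C)[C@@]2(CC#C)C1 | intermediate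
10 | 1-[(4-methoxybenzyloxy)methyl]-3,6-dioxo-4a-(prop-2-yn-1-yl)octahydro-1H-isochromene-4-carboxylic acid (not isolated) | O=C1CC[C@H]2[C@H](COCc3ccc(OC)cc3)OC(=O)C(C(=O)O)[C@@]2(CC#C)C1 | intermediate
11 | 1-[(4-methoxybenzyloxy)methyl]-4a-(prop-2-yn-1-yl)hexahydro-1H-isochromene-3,6-dione, cis-fused | O=C1CC[C@H]2[C@H](COCc3ccc(OC)cc3)OC(=O)C[C@@]2(CC#C)C1 | intermediate
12 | tricyclic hydroxy lactone: δ-lactone (O–C10, C5=O, C6H2) cis-fused at C8–C9 to the 13-hydroxy-16-methylene bicyclo[3.2.1]octane | C=C1C[C@]23C[C@@]1(O)CC[C@H]2[C@H](COCc4ccc(OC)cc4)OC(=O)C3 | intermediate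
13 | 13-O-triethylsilyl ether of 12 | C=C1C[C@]23C[C@@]1(O[Si](CC)(CC)CC)CC[C@H]2[C@H](COCc4ccc(OC)cc4)OC(=O)C3 | intermediate
14 | formaldehyde | C=O | starting material
15 | 6-(hydroxymethyl) derivative of 13, C7 cis to C15 | C=C1C[C@]23C[C@@]1(O[Si](CC)(CC)CC)CC[C@H]2[C@H](COCc4ccc(OC)cc4)OC(=O)[C@@H]3CO | intermediate
16 | 7-O-tert-butyldimethylsilyl ether of 15 | C=C1C[C@]23C[C@@]1(O[Si](CC)(CC)CC)CC[C@H]2[C@H](COCc4ccc(OC)cc4)OC(=O)[C@@H]3CO[Si](C)(C)C(C)(C)C | intermediate
17 | C5,C10-diol from reduction of 16 | C=C1C[C@@]2(C[C@@]1(O[Si](CC)(CC)CC)CC[C@H]2[C@@H](O)COCc4ccc(OC)cc4)[C@@H](CO[Si](C)(C)C(C)(C)C)CO | intermediate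
18 | keto aldehyde (C10 ketone, C5 aldehyde) | C=C1C[C@@]2(C[C@@]1(O[Si](CC)(CC)CC)CC[C@H]2C(=O)COCc4ccc(OC)cc4)[C@@H](CO[Si](C)(C)C(C)(C)C)C=O | intermediate
19 | 2-(triphenylphosphoranylidene)propanal | CC(C=O)=P(c1ccccc1)(c1ccccc1)c1ccccc1 | starting material
20 | bicyclo[3.2.1]octane keto (E)-2-methyl enal (precursor of the key step) | C=C1C[C@@]2(C[C@@]1(O[Si](CC)(CC)CC)CC[C@H]2C(=O)COCc4ccc(OC)cc4)[C@@H](CO[Si](C)(C)C(C)(C)C)/C=C(\C)C=O | intermediate
21 | B/C/D tricycle with cis-fused α-methyl γ-lactone (product of the key step) | C=C1C[C@]23C[C@@]1(O[Si](CC)(CC)CC)CC[C@H]2[C@@]1(COCc4ccc(OC)cc4)OC(=O)[C@H](C)[C@H]1[C@@H]3CO[Si](C)(C)C(C)(C)C | intermediate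
22 | acetaldehyde | CC=O | starting material
23 | 4-(1-hydroxyethyl) lactone, C3 epimers | C=C1C[C@]23C[C@@]1(O[Si](CC)(CC)CC)CC[C@H]2[C@@]1(COCc4ccc(OC)cc4)OC(=O)[C@](C)(C(C)O)[C@H]1[C@@H]3CO[Si](C)(C)C(C)(C)C | intermediate
24 | C1,C3-diol, C3 epimers | C=C1C[C@]23C[C@@]1(O[Si](CC)(CC)CC)CC[C@H]2[C@@]1(CO)OC(=O)[C@](C)(C(C)O)[C@H]1[C@@H]3CO[Si](C)(C)C(C)(C)C | intermediate
25 | 4-acetyl lactone with C1 aldehyde | C=C1C[C@]23C[C@@]1(O[Si](CC)(CC)CC)CC[C@H]2[C@@]1(C=O)OC(=O)[C@](C)(C(C)=O)[C@H]1[C@@H]3CO[Si](C)(C)C(C)(C)C | intermediate
26 | 1β-hydroxy-3-oxo tetracyclic lactone, 13-OTES, 7-OTBS | C=C1C[C@]23C[C@@]1(O[Si](CC)(CC)CC)CC[C@H]2[C@@]12OC(=O)[C@@](C)([C@H]1[C@@H]3CO[Si](C)(C)C(C)(C)C)C(=O)C[C@H]2O | intermediate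
27 | 1β,3β-dihydroxy tetracyclic lactone, 13-OTES, 7-OTBS | C=C1C[C@]23C[C@@]1(O[Si](CC)(CC)CC)CC[C@H]2[C@@]12OC(=O)[C@@](C)([C@H]1[C@@H]3CO[Si](C)(C)C(C)(C)C)[C@@H](O)C[C@H]2O | intermediate
28 | 1β,3β,13-trihydroxy lactone with C7 primary alcohol | C=C1C[C@]23C[C@@]1(O)CC[C@H]2[C@@]12OC(=O)[C@@](C)([C@H]1[C@@H]3CO)[C@@H](O)C[C@H]2O | intermediate
29 | GA55 | C=C1C[C@]23C[C@@]1(O)CC[C@H]2[C@@]12OC(=O)[C@@](C)([C@H]1[C@@H]3C(=O)O)[C@@H](O)C[C@H]2O | target

## Step count and risk

Total step count: 20. Longest linear sequence: 20 steps (from 1 and 2; the route is linear, and the other starting materials enter as single building blocks).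

Least certain steps:

Step 13 (key step). Formation of the Breslow intermediate from the α-branched enal may be slow, so that protonation at C5, or amidine-mediated enolisation at C1 and epimerisation at C9 of the ketone, outruns ring closure. The fallback replaces carbene umpolung by a reductive ketyl–olefin coupling. It sets out from 18: Wittig reaction with methyl 2-(triphenylphosphoranylidene)propanoate gives the keto enoate F1. SmI2 in THF/MeOH at −78 °C then generates the C10 ketyl, which adds 5-exo-trig to C5, and the samarium alkoxide lactonises onto the ester; this returns to the route at 21.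

Step 1. The aldehyde 2 may self-condense under enamine catalysis, and the β-keto ketal may open by elimination of the ketal oxygen. The fallback sets C9 by a reduction with dynamic kinetic resolution instead. It sets out from 2: the lithium enolate of commercial 3-ethoxycyclohex-2-en-1-one (LiN(iPr)2, THF, −78 °C) adds to 2 to give the racemic aldol F2, and Dess–Martin oxidation gives the enolised β-diketone F3. Transfer hydrogenation with RuCl(p-cymene)[TsDPEN] of the appropriate hand in HCO2H/Et3N reduces the exocyclic ketone while C9 equilibrates, giving the anti hydroxy ketone F4. Addition of 4 gives the tertiary carbinol F5, which on treatment with aqueous acid undergoes the Stork–Danheiser transposition and rejoins the route at 6.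

Step 8. Facial selectivity at C6 may be poor or reversed, because the two faces of the enolate differ only by the axial C14 on one side and the equatorial C15 on the other. The fallback makes protonation rather than alkylation the stereodetermining event. It sets out from 13: if step 8 delivers mainly the C6-epimeric hydroxymethyl lactone F6, dehydration with DCC/CuCl gives the α-methylene lactone F7. Copper-catalysed conjugate borylation (CuCl, NaOtBu, a bisphosphine, B2pin2, MeOH) puts boron on C7, and the copper enolate is protonated at C6 on the face that formaldehyde had preferred, which places C7 on the other face in the boronate F8. Oxidation with NaBO3 returns to the route at 15.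

Step 17. Enamine formation at the methyl ketone beside the quaternary C4 may be slow, and the ketol may dehydrate or the β-keto lactone may be attacked by the amine. The fallback is a Mukaiyama aldol instead of enamine catalysis. It sets out from 25: TMSOTf/Et3N in CH2Cl2 at −78 °C converts the acetyl group into the enol silane F9, which adds to the silyl-triflate-activated aldehyde to give the 1-O-trimethylsilyl aldol F10. Methanolysis with citric acid returns to the route at 26.

Step 20. Over-oxidation of the secondary alcohols, or capture of the intermediate C7 aldehyde by the 1β- or 3β-hydroxyl as a lactol that is oxidised to a lactone, may compete with formation of the acid. The fallback masks the syn-1,3-diol before the oxidation. It sets out from 27: 2,2-dimethoxypropane/PPTS gives the 1,3-acetonide F11, HF·pyridine removes both silyl groups to give the acetonide diol F12, and TEMPO/PhI(OAc)2 in MeCN/H2O gives the acetonide acid F13. Aqueous AcOH at rt removes the acetonide and returns to the route at 29.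

## Further compounds

F1 | step 13 | keto (E)-enoate, methyl ester analogue of 20 | C=C1C[C@@]2(C[C@@]1(O[Si](CC)(CC)CC)CC[C@H]2C(=O)COCc4ccc(OC)cc4)[C@@H](CO[Si](C)(C)C(C)(C)C)/C=C(\C)C(=O)OC
F2 | step 1 | 3-ethoxy-6-[1-hydroxy-2-(4-methoxybenzyloxy)ethyl]cyclohex-2-en-1-one, racemic diastereomer mixture | CCOC1=CC(=O)C(CC1)C(O)COCc1ccc(OC)cc1
F3 | step 1 | 3-ethoxy-6-[(4-methoxybenzyloxy)acetyl]cyclohex-2-en-1-one | CCOC1=CC(=O)C(CC1)C(=O)COCc1ccc(OC)cc1
F4 | step 1 | (6S)-3-ethoxy-6-[(1R)-1-hydroxy-2-(4-methoxybenzyloxy)ethyl]cyclohex-2-en-1-one | CCOC1=CC(=O)[C@@H](CC1)[C@@H](O)COCc1ccc(OC)cc1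
F5 | step 1 | 3-ethoxy-6-[(1R)-1-hydroxy-2-(4-methoxybenzyloxy)ethyl]-1-(prop-2-yn-1-yl)cyclohex-2-en-1-ol, C1 epimers | CCOC1=CC(O)(CC#C)[C@@H](CC1)[C@@H](O)COCc1ccc(OC)cc1
F6 | step 8 | C6 epimer of 15 | C=C1C[C@]23C[C@@]1(O[Si](CC)(CC)CC)CC[C@H]2[C@H](COCc4ccc(OC)cc4)OC(=O)[C@H]3CO
F7 | step 8 | 6-methylene lactone | C=C1C[C@]23C[C@@]1(O[Si](CC)(CC)CC)CC[C@H]2[C@H](COCc4ccc(OC)cc4)OC(=O)C3=C
F8 | step 8 | 6-[(pinacolatoboryl)methyl] lactone, C7 cis to C15 | C=C1C[C@]23C[C@@]1(O[Si](CC)(CC)CC)CC[C@H]2[C@H](COCc4ccc(OC)cc4)OC(=O)[C@@H]3CB4OC(C)(C)C(C)(C)O4
F9 | step 17 | trimethylsilyl enol ether of the C4 acetyl group of 25 | C=C1C[C@]23C[C@@]1(O[Si](CC)(CC)CC)CC[C@H]2[C@@]1(C=O)OC(=O)[C@](C)(C(=C)O[Si](C)(C)C)[C@H]1[C@@H]3CO[Si](C)(C)C(C)(C)C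
F10 | step 17 | 1-O-trimethylsilyl ether of 26 | C=C1C[C@]23C[C@@]1(O[Si](CC)(CC)CC)CC[C@H]2[C@@]12OC(=O)[C@@](C)([C@H]1[C@@H]3CO[Si](C)(C)C(C)(C)C)C(=O)C[C@H]2O[Si](C)(C)C
F11 | step 20 | 1,3-O-isopropylidene acetal of 27 | C=C1C[C@]23C[C@@]1(O[Si](CC)(CC)CC)CC[C@H]2[C@@]12OC(=O)[C@@](C)([C@H]1[C@@H]3CO[Si](C)(C)C(C)(C)C)[C@@H]4C[C@H]2OC(C)(C)O4
F12 | step 20 | 1,3-O-isopropylidene acetal with free 13-hydroxyl and C7 alcohol | C=C1C[C@]23C[C@@]1(O)CC[C@H]2[C@@]12OC(=O)[C@@](C)([C@H]1[C@@H]3CO)[C@@H]4C[C@H]2OC(C)(C)O4
F13 | step 20 | 1,3-O-isopropylidene acetal of GA55 | C=C1C[C@]23C[C@@]1(O)CC[C@H]2[C@@]12OC(=O)[C@@](C)([C@H]1[C@@H]3C(=O)O)[C@@H]4C[C@H]2OC(C)(C)O4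
A1 | alternative 1 | methyl 3,3-dimethoxy-5-oxocyclopent-1-ene-1-carboxylate | COC(=O)C1=CC(OC)(OC)CC1=O
A2 | alternative 1 | [2-(1,3-dioxolan-2-yl)ethyl]magnesium bromide | Br[Mg]CCC1OCCO1
A3 | alternative 1 | 3-bromo-1-(trimethylsilyl)propyne | C[Si](C)(C)C#CCBr
A4 | alternative 1 | 2,2,3-trisubstituted cyclopentanone with all four arms | C[Si](C)(C)C#CC[C@]1(C(=O)OC)[C@@H](CCC2OCCO2)C(OC)(OC)CC1=O
A5 | alternative 2 | ring B iodide with C13 ester arm and prop-2-ynyl group | C#CC[C@]1(CI)[C@@H](CCC(=O)OC)C(OC)(OC)C[C@@H]1C(=O)OC
A6 | alternative 2 | B/C/D tricyclic 13-hydroxy-16-ene ketal ester | C=C1C[C@]23C[C@@]1(O)CC[C@H]2C(OC)(OC)C[C@@H]3C(=O)OC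
A7 | alternative 3 | 4-acetyl lactone with C1 aldehyde, 13-OTMS, C7 2-(trimethylsilyl)ethyl ester | C=C1C[C@]23C[C@@]1(O[Si](C)(C)C)CC[C@H]2[C@@]1(C=O)OC(=O)[C@](C)(C(C)=O)[C@H]1[C@@H]3C(=O)OCC[Si](C)(C)C
A8 | alternative 3 | 1β-hydroxy-3-oxo tetracyclic lactone | C=C1C[C@]23C[C@@]1(O[Si](C)(C)C)CC[C@H]2[C@@]12OC(=O)[C@@](C)([C@H]1[C@@H]3C(=O)OCC[Si](C)(C)C)C(=O)C[C@H]2O
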